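Everything rests on disconnecting the polyene at the C14'–C15' single bond, where the methyl-branched E-alkene C13'=C14' of the hydroxylated half meets the central C15=C15' unit of the chain that links the two cyclohexene rings. The key step exploits this feature: zirconium-catalysed methylalumination of a terminal alkyne C13'≡C14' adds the C13' methyl and a C14'–Al bond syn, and palladium/zinc-catalysed coupling with a C15' bromide forms C14'–C15'. Trienyne, Me3Al and 1-bromopentaene are thus joined in one operation; the precursor is a methyl-free terminal enyne. Both rings derive from one enone through antipodal CBS reductions and suprafacial Still–Wittig shifts.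

Key step: step 25

Remark: carotenoid locants are used (unprimed C1–C15 for the half carrying the 3-methylbut-2-enyl group, primed locants for the half carrying the hydroxylated side chain), and 2,4,4-trimethylcyclohex-2-en-1-one 11 is taken to be a catalogue chemical.

**Two-carbon and four-carbon linchpins, C8–C14 phosphonate**

Step 1
Reactants: 1 acetylene
Product: 2 (E)-1-bromo-2-iodoethene
Conditions: IBr, 48% aq. HBr, 0 °C
Reagents that add atoms: iodine monobromide, IBr
Why: Electrophilic anti-addition of I–Br across ethyne (alkyne halogenation through a bridged iodonium ion) should give the E-dihaloethene.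

Step 2
Reactants: 3 ethynyltrimethylsilane; 2 (E)-1-bromo-2-iodoethene
Product: 5 (E)-(4-bromobut-3-en-1-yn-1-yl)trimethylsilane, via zinc acetylide 4 (not isolated)
Conditions: n-BuLi, THF, −78 °C; ZnBr2, 0 °C; then 2, Pd(PPh3)4 (3 mol%), 0 → 23 °C
Reagents that add atoms: none
Why: Negishi coupling of the alkynylzinc reagent should occur only at the weaker C–I bond, so the C–Br bond and the E geometry are kept.

Step 3
Reactants: 6 prop-2-yn-1-ol; 5 (E)-(4-bromobut-3-en-1-yn-1-yl)trimethylsilane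
Product: 8 (2E,4E)-2-methyl-7-(trimethylsilyl)hepta-2,4-dien-6-yn-1-ol, via alkenylalane 7 (not isolated)
Conditions: Me3Al (3 equiv), Cp2ZrCl2 (25 mol%), CH2Cl2, 0 → 23 °C; then 5, ZnCl2 (0.5 equiv), Pd(PPh3)4 (5 mol%), THF, 23 °C
Reagents that add atoms: trimethylaluminium, C[Al](C)C
Why: Zirconium-catalysed syn-methylalumination of the terminal alkyne (Negishi carboalumination, run on the aluminium alkoxide) followed by palladium/zinc cross-coupling with the bromoenyne should give the 2E,4E-dienynol with retention at both alkenes.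

Step 4
Reactants: 8 (2E,4E)-2-methyl-7-(trimethylsilyl)hepta-2,4-dien-6-yn-1-ol
Product: 9 [(3E,5E)-7-bromo-6-methylhepta-3,5-dien-1-yn-1-yl]trimethylsilane
Conditions: CBr4, PPh3, CH2Cl2, 0 °C
Reagents that add atoms: tetrabromomethane, BrC(Br)(Br)Br
Why: Appel bromination converts the primary allylic alcohol into the bromide under neutral conditions by SN2 displacement of the oxyphosphonium ion, without allylic transposition.

Step 5
Reactants: 9 [(3E,5E)-7-bromo-6-methylhepta-3,5-dien-1-yn-1-yl]trimethylsilane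
Product: 10 diethyl [(2E,4E)-2-methyl-7-(trimethylsilyl)hepta-2,4-dien-6-yn-1-yl]phosphonate
Conditions: P(OEt)3, 90 °C
Reagents that add atoms: triethyl phosphite, CCOP(OCC)OCC
Why: Michaelis–Arbuzov reaction of the primary allylic bromide should proceed by direct attack at CH2, because SN2' attack would break the conjugated dienyne.

**Common ring precursor**

Step 6
Reactants: 11 2,4,4-trimethylcyclohex-2-en-1-one
Product: 12 2,4,4-trimethylcyclohexa-2,5-dien-1-one
Conditions: DDQ, 1,4-dioxane, reflux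
Reagents that add atoms: none
Why: DDQ dehydrogenation (hydride abstraction from C5 of the C1–C6 enol) introduces the second enone double bond, and the quaternary C4 excludes aromatisation or any other dienone.

Step 7
Reactants: 12 2,4,4-trimethylcyclohexa-2,5-dien-1-one
Product: 13 (5R)-2,4,4-trimethyl-5-vinylcyclohex-2-en-1-one
Conditions: potassium vinyltrifluoroborate (2 equiv), [Rh(cod)2]PF6 (3 mol%), (R)-BINAP (3.3 mol%), toluene/H2O (4:1), 105 °C
Reagents that add atoms: potassium vinyltrifluoroborate, C=C[B-](F)(F)F.[K+]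
Why: Hayashi–Miyaura rhodium-catalysed asymmetric 1,4-addition should take place only at the unsubstituted enone (the α-methyl enone is inert), the (R)-BINAP–rhodium vinyl species selecting one enantiotopic face with the same topological sense as in cyclohex-2-enone and so setting the (R) centre that becomes C2 and C2'.

Step 8
Reactants: 13 (5R)-2,4,4-trimethyl-5-vinylcyclohex-2-en-1-one
Product: 14 2-[(1S)-2,2,4-trimethyl-5-oxocyclohex-3-en-1-yl]acetaldehyde
Conditions: PdCl2(PhCN)2 (12 mol%), CuCl2·2H2O (12 mol%), AgNO2 (6 mol%), O2 (1 atm), t-BuOH/MeNO2 (15:1), 23 °C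
Reagents that add atoms: dioxygen, O=O
Why: The nitrite-modified, aldehyde-selective Wacker oxidation should place oxygen on the terminal carbon of the vinyl group (anti-Markovnikov attack reinforced by the branched neighbour) and leave the electron-poor enone untouched.

**Half with the 3-methylbut-2-enyl group (2,6-cis ring)**

Step 9
Reactants: 14 2-[(1S)-2,2,4-trimethyl-5-oxocyclohex-3-en-1-yl]acetaldehyde
Product: 15 (5S)-2,4,4-trimethyl-5-(3-methylbut-2-en-1-yl)cyclohex-2-en-1-one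
Conditions: isopropyltriphenylphosphonium iodide, n-BuLi, THF, 0 °C; then 14, −78 → 0 °C
Reagents that add atoms: isopropyltriphenylphosphonium iodide, CC(C)[P+](c1ccccc1)(c1ccccc1)c1ccccc1.[I-]
Why: Wittig olefination with the non-stabilised isopropylidene ylide is chemoselective for the aldehyde over the hindered enone and builds the 3-methylbut-2-enyl group.

Step 10
Reactants: 15 (5S)-2,4,4-trimethyl-5-(3-methylbut-2-en-1-yl)cyclohex-2-en-1-one
Product: 16 (1R,5S)-2,4,4-trimethyl-5-(3-methylbut-2-en-1-yl)cyclohex-2-en-1-ol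
Conditions: (S)-Me-CBS oxazaborolidine (20 mol%), catecholborane (1.8 equiv), toluene, −78 °C
Reagents that add atoms: none
Why: Corey–Bakshi–Shibata 1,2-reduction with the (S)-catalyst, the alkenyl side of the enone acting as the large group, should give the (1R)-carbinol cis to the side chain, which is also the sense of axial hydride delivery (matched case).

Step 11
Reactants: 16 (1R,5S)-2,4,4-trimethyl-5-(3-methylbut-2-en-1-yl)cyclohex-2-en-1-ol
Product: 17 tributyl({[(1R,5S)-2,4,4-trimethyl-5-(3-methylbut-2-en-1-yl)cyclohex-2-en-1-yl]oxy}methyl)stannane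
Conditions: KH, THF, 0 °C; Bu3SnCH2I, 23 °C
Reagents that add atoms: tributyl(iodomethyl)stannane, CCCC[Sn](CCCC)(CCCC)CI
Why: Williamson etherification of the potassium alkoxide with the reactive primary iodide should give the stannylmethyl ether without touching the carbinol configuration.

Step 12
Reactants: 17 tributyl({[(1R,5S)-2,4,4-trimethyl-5-(3-methylbut-2-en-1-yl)cyclohex-2-en-1-yl]oxy}methyl)stannane
Product: 19 [(1R,5S)-2,6,6-trimethyl-5-(3-methylbut-2-en-1-yl)cyclohex-2-en-1-yl]methanol, via lithiomethyl ether 18 (not isolated)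
Conditions: n-BuLi, THF, −78 °C
Reagents that add atoms: none
Why: Tin–lithium exchange triggers the Still–Wittig [2,3]-sigmatropic rearrangement, whose suprafacial five-membered transition state transfers the C4–O configuration to C6, so the hydroxymethyl group should emerge cis to the C2 side chain with the C4=C5 alkene in place.

Step 13
Reactants: 19 [(1R,5S)-2,6,6-trimethyl-5-(3-methylbut-2-en-1-yl)cyclohex-2-en-1-yl]methanol
Product: 20 (1R,5S)-2,6,6-trimethyl-5-(3-methylbut-2-en-1-yl)cyclohex-2-ene-1-carbaldehyde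
Conditions: Dess–Martin periodinane, NaHCO3, CH2Cl2, 0 °C
Reagents that add atoms: none
Why: Buffered Dess–Martin oxidation should give the β,γ-unsaturated aldehyde without epimerisation at C6 or migration of the ring alkene.

Step 14
Reactants: 20 (1R,5S)-2,6,6-trimethyl-5-(3-methylbut-2-en-1-yl)cyclohex-2-ene-1-carbaldehyde; 10 diethyl [(2E,4E)-2-methyl-7-(trimethylsilyl)hepta-2,4-dien-6-yn-1-yl]phosphonate
Product: 21 trimethyl{(3E,5E,7E)-6-methyl-8-[(1R,5S)-2,6,6-trimethyl-5-(3-methylbut-2-en-1-yl)cyclohex-2-en-1-yl]octa-3,5,7-trien-1-yn-1-yl}silane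
Conditions: 10, NaN(SiMe3)2, THF, −78 °C; then 20, −78 → 0 °C
Reagents that add atoms: none
Why: Horner–Wadsworth–Emmons olefination with the allylic phosphonate anion should form the E C7=C8 alkene and bring in C8–C14 in one step, the fully preformed anion and low temperature sparing the C6 stereocentre.

Step 15
Reactants: 21 trimethyl{(3E,5E,7E)-6-methyl-8-[(1R,5S)-2,6,6-trimethyl-5-(3-methylbut-2-en-1-yl)cyclohex-2-en-1-yl]octa-3,5,7-trien-1-yn-1-yl}silane
Product: 22 (4S,6R)-1,5,5-trimethyl-4-(3-methylbut-2-en-1-yl)-6-[(1E,3E,5E)-3-methylocta-1,3,5-trien-7-yn-1-yl]cyclohex-1-ene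
Conditions: K2CO3 (cat.), MeOH/THF, 23 °C
Reagents that add atoms: none
Why: Base-catalysed methanolysis cleaves the alkynyl C–Si bond and frees the terminal alkyne.

Step 16
Reactants: 22 (4S,6R)-1,5,5-trimethyl-4-(3-methylbut-2-en-1-yl)-6-[(1E,3E,5E)-3-methylocta-1,3,5-trien-7-yn-1-yl]cyclohex-1-ene; 2 (E)-1-bromo-2-iodoethene
Product: 24 (4S,6R)-6-[(1E,3E,5E,7E,9E)-10-bromo-3,7-dimethyldeca-1,3,5,7,9-pentaen-1-yl]-1,5,5-trimethyl-4-(3-methylbut-2-en-1-yl)cyclohex-1-ene, via alkenylalane 23 (not isolated)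
Conditions: Me3Al (2 equiv), Cp2ZrCl2 (25 mol%), ClCH2CH2Cl, 23 °C; then 2 (1.5 equiv), Pd2(dba)3 (2.5 mol%), P(2-furyl)3 (10 mol%), ZnCl2 (0.5 equiv), THF, 0 → 23 °C, dark
Reagents that add atoms: trimethylaluminium, C[Al](C)C
Why: Negishi methylalumination installs the C13 methyl and the C14–Al bond syn, and palladium/zinc coupling at the C–I bond of the excess dihaloethene should deliver the all-E 1-bromopentaene with the C–Br bond intact.

**Half with the hydroxylated side chain (2,6-trans ring)**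

Step 17
Reactants: 14 2-[(1S)-2,2,4-trimethyl-5-oxocyclohex-3-en-1-yl]acetaldehyde
Product: 25 (2E)-2-methyl-4-[(1S)-2,2,4-trimethyl-5-oxocyclohex-3-en-1-yl]but-2-enal
Conditions: 2-(triphenylphosphoranylidene)propanal (1.3 equiv), toluene, 80 °C
Reagents that add atoms: 2-(triphenylphosphoranylidene)propanal, CC(C=O)=P(c1ccccc1)(c1ccccc1)c1ccccc1
Why: Wittig olefination with the stabilised α-methyl ylide reacts only with the aliphatic aldehyde and should give the E-configured trisubstituted enal.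

Step 18
Reactants: 25 (2E)-2-methyl-4-[(1S)-2,2,4-trimethyl-5-oxocyclohex-3-en-1-yl]but-2-enal
Product: 26 (1S,5S)-5-[(2E)-4-hydroxy-3-methylbut-2-en-1-yl]-2,4,4-trimethylcyclohex-2-en-1-ol
Conditions: (R)-Me-CBS oxazaborolidine (30 mol%), catecholborane (3.5 equiv), toluene, −78 °C
Reagents that add atoms: none
Why: Corey–Bakshi–Shibata reduction takes the enal to the primary allylic alcohol and, under control of the (R)-catalyst, the ring ketone to the (1S)-carbinol trans to the side chain, the reagent overriding the weak substrate bias.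

Step 19
Reactants: 26 (1S,5S)-5-[(2E)-4-hydroxy-3-methylbut-2-en-1-yl]-2,4,4-trimethylcyclohex-2-en-1-ol
Product: 27 (1S,5S)-5-[(2E)-4-{[tert-butyl(dimethyl)silyl]oxy}-3-methylbut-2-en-1-yl]-2,4,4-trimethylcyclohex-2-en-1-ol
Conditions: TBSCl (1.05 equiv), imidazole, CH2Cl2, −20 °C
Reagents that add atoms: tert-butyl(chloro)dimethylsilane, CC(C)(C)[Si](C)(C)Cl
Why: Silylation should be selective for the unhindered primary allylic hydroxyl over the secondary ring carbinol flanked by the methyl-bearing alkene.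

Step 20
Reactants: 27 (1S,5S)-5-[(2E)-4-{[tert-butyl(dimethyl)silyl]oxy}-3-methylbut-2-en-1-yl]-2,4,4-trimethylcyclohex-2-en-1-ol
Product: 28 tributyl({[(1S,5S)-5-[(2E)-4-{[tert-butyl(dimethyl)silyl]oxy}-3-methylbut-2-en-1-yl]-2,4,4-trimethylcyclohex-2-en-1-yl]oxy}methyl)stannane
Conditions: KH, THF, 0 °C; Bu3SnCH2I, 23 °C
Reagents that add atoms: tributyl(iodomethyl)stannane, CCCC[Sn](CCCC)(CCCC)CI
Why: Williamson etherification of the potassium alkoxide, as in step 11, with the silyl ether inert to KH.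

Step 21
Reactants: 28 tributyl({[(1S,5S)-5-[(2E)-4-{[tert-butyl(dimethyl)silyl]oxy}-3-methylbut-2-en-1-yl]-2,4,4-trimethylcyclohex-2-en-1-yl]oxy}methyl)stannane
Product: 30 [(1S,5R)-5-[(2E)-4-{[tert-butyl(dimethyl)silyl]oxy}-3-methylbut-2-en-1-yl]-2,6,6-trimethylcyclohex-2-en-1-yl]methanol, via lithiomethyl ether 29 (not isolated)
Conditions: n-BuLi, THF, −78 °C
Reagents that add atoms: none
Why: Still–Wittig [2,3]-sigmatropic rearrangement after tin–lithium exchange transfers the C4'–O configuration suprafacially to C6', so the hydroxymethyl group should emerge trans to the C2' side chain.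

Step 22
Reactants: 30 [(1S,5R)-5-[(2E)-4-{[tert-butyl(dimethyl)silyl]oxy}-3-methylbut-2-en-1-yl]-2,6,6-trimethylcyclohex-2-en-1-yl]methanol
Product: 31 (1S,5R)-5-[(2E)-4-{[tert-butyl(dimethyl)silyl]oxy}-3-methylbut-2-en-1-yl]-2,6,6-trimethylcyclohex-2-ene-1-carbaldehyde
Conditions: Dess–Martin periodinane, NaHCO3, CH2Cl2, 0 °C
Reagents that add atoms: none
Why: Buffered Dess–Martin oxidation, as in step 13, should keep the C6' configuration and the position of the ring alkene.

Step 23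
Reactants: 31 (1S,5R)-5-[(2E)-4-{[tert-butyl(dimethyl)silyl]oxy}-3-methylbut-2-en-1-yl]-2,6,6-trimethylcyclohex-2-ene-1-carbaldehyde; 10 diethyl [(2E,4E)-2-methyl-7-(trimethylsilyl)hepta-2,4-dien-6-yn-1-yl]phosphonate
Product: 32 tert-butyl(dimethyl)({(2E)-2-methyl-4-[(1R,5S)-4,6,6-trimethyl-5-[(1E,3E,5E)-3-methyl-8-(trimethylsilyl)octa-1,3,5-trien-7-yn-1-yl]cyclohex-3-en-1-yl]but-2-en-1-yl}oxy)silane
Conditions: 10, NaN(SiMe3)2, THF, −78 °C; then 31, −78 → 0 °C
Reagents that add atoms: none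
Why: Horner–Wadsworth–Emmons olefination, as in step 14, should give the E C7'=C8' alkene and complete C8'–C14'.

Step 24
Reactants: 32 tert-butyl(dimethyl)({(2E)-2-methyl-4-[(1R,5S)-4,6,6-trimethyl-5-[(1E,3E,5E)-3-methyl-8-(trimethylsilyl)octa-1,3,5-trien-7-yn-1-yl]cyclohex-3-en-1-yl]but-2-en-1-yl}oxy)silane
Product: 33 (2E)-2-methyl-4-[(1R,5S)-4,6,6-trimethyl-5-[(1E,3E,5E)-3-methylocta-1,3,5-trien-7-yn-1-yl]cyclohex-3-en-1-yl]but-2-en-1-ol
Conditions: TBAF (2.5 equiv), THF, 0 → 23 °C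
Reagents that add atoms: none
Why: Fluoride cleaves the O–Si and the alkynyl C–Si bonds in one operation, so no protecting group has to be removed after the polyene is complete.

**Union**

Step 25
Reactants: 33 (2E)-2-methyl-4-[(1R,5S)-4,6,6-trimethyl-5-[(1E,3E,5E)-3-methylocta-1,3,5-trien-7-yn-1-yl]cyclohex-3-en-1-yl]but-2-en-1-ol; 24 (4S,6R)-6-[(1E,3E,5E,7E,9E)-10-bromo-3,7-dimethyldeca-1,3,5,7,9-pentaen-1-yl]-1,5,5-trimethyl-4-(3-methylbut-2-en-1-yl)cyclohex-1-ene
Product: 35 (all-E,2S,6R,2'R,6'S)-2-(3-methylbut-2-enyl)-2'-[(2E)-4-hydroxy-3-methylbut-2-enyl]-ε,ε-carotene (CNP0304855.1), via alkenylalane 34 (not isolated)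
Conditions: Me3Al (4 equiv), Cp2ZrCl2 (30 mol%), ClCH2CH2Cl, 0 → 23 °C; then 24 (0.9 equiv), Pd2(dba)3 (2.5 mol%), P(2-furyl)3 (10 mol%), ZnCl2 (0.5 equiv), THF, 23 °C, argon, dark
Reagents that add atoms: trimethylaluminium, C[Al](C)C
Why: Me3Al first turns the hydroxyl into an aluminium alkoxide, and the zirconocene-activated Al–CH3 bond then adds syn across the terminal alkyne, methyl to C13' and aluminium to C14' (Negishi zirconium-catalysed carboalumination), which fixes the E geometry of C13'=C14'. Oxidative addition of the C15'–Br bond of 24 to zerovalent palladium, aluminium-to-zinc-to-palladium transmetalation and reductive elimination then form the C14'–C15' bond with retention at both alkenes; the closest known reaction type is the zirconium/palladium/zinc assembly of carotenes from polyenynes and E-haloalkenes. No ring is closed and no stereocentre is created, the four ring stereocentres being spectators. The step needs regioselective methylalumination (secured by the terminal alkyne, unhindered at C14'), chemoselectivity for the alkyne over the alkenes of both partners (zirconocene methylalumination does not touch them under these conditions) and retention of E geometry (secured by the mild, base-free coupling in the dark).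

**Compound list**

1 | acetylene | C#C | starting material
2 | (E)-1-bromo-2-iodoethene | Br/C=C/I | intermediate
3 | ethynyltrimethylsilane | C#C[Si](C)(C)C | starting material
4 | bromo[(trimethylsilyl)ethynyl]zinc | C[Si](C)(C)C#C[Zn]Br | intermediate
5 | (E)-(4-bromobut-3-en-1-yn-1-yl)trimethylsilane | C[Si](C)(C)C#C/C=C/Br | intermediate
6 | prop-2-yn-1-ol | C#CCO | starting material
7 | {(1E)-3-[(dimethylalumanyl)oxy]-2-methylprop-1-en-1-yl}dimethylalumane | C[Al](C)/C=C(\C)CO[Al](C)C | intermediate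
8 | (2E,4E)-2-methyl-7-(trimethylsilyl)hepta-2,4-dien-6-yn-1-ol | OC/C(C)=C/C=C/C#C[Si](C)(C)C | intermediate
9 | [(3E,5E)-7-bromo-6-methylhepta-3,5-dien-1-yn-1-yl]trimethylsilane | BrC/C(C)=C/C=C/C#C[Si](C)(C)C | intermediate
10 | diethyl [(2E,4E)-2-methyl-7-(trimethylsilyl)hepta-2,4-dien-6-yn-1-yl]phosphonate | CCOP(=O)(OCC)C/C(C)=C/C=C/C#C[Si](C)(C)C | intermediate
11 | 2,4,4-trimethylcyclohex-2-en-1-one | CC1=CC(C)(C)CCC1=O | starting material
12 | 2,4,4-trimethylcyclohexa-2,5-dien-1-one | CC1=CC(C)(C)C=CC1=O | intermediate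
13 | (5R)-2,4,4-trimethyl-5-vinylcyclohex-2-en-1-one | C=C[C@H]1CC(=O)C(C)=CC1(C)C | intermediate
14 | 2-[(1S)-2,2,4-trimethyl-5-oxocyclohex-3-en-1-yl]acetaldehyde | O=CC[C@H]1CC(=O)C(C)=CC1(C)C | intermediate
15 | (5S)-2,4,4-trimethyl-5-(3-methylbut-2-en-1-yl)cyclohex-2-en-1-one | CC(C)=CC[C@H]1CC(=O)C(C)=CC1(C)C | intermediate
16 | (1R,5S)-2,4,4-trimethyl-5-(3-methylbut-2-en-1-yl)cyclohex-2-en-1-ol | CC(C)=CC[C@H]1C[C@@H](O)C(C)=CC1(C)C | intermediate
17 | tributyl({[(1R,5S)-2,4,4-trimethyl-5-(3-methylbut-2-en-1-yl)cyclohex-2-en-1-yl]oxy}methyl)stannane | CC(C)=CC[C@H]1C[C@@H](OC[Sn](CCCC)(CCCC)CCCC)C(C)=CC1(C)C | intermediate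
18 | ({[(1R,5S)-2,4,4-trimethyl-5-(3-methylbut-2-en-1-yl)cyclohex-2-en-1-yl]oxy}methyl)lithium | CC(C)=CC[C@H]1C[C@@H](OC[Li])C(C)=CC1(C)C | intermediate
19 | [(1R,5S)-2,6,6-trimethyl-5-(3-methylbut-2-en-1-yl)cyclohex-2-en-1-yl]methanol | CC(C)=CC[C@H]1CC=C(C)[C@@H](CO)C1(C)C | intermediate
20 | (1R,5S)-2,6,6-trimethyl-5-(3-methylbut-2-en-1-yl)cyclohex-2-ene-1-carbaldehyde | CC(C)=CC[C@H]1CC=C(C)[C@@H](C=O)C1(C)C | intermediate
21 | trimethyl{(3E,5E,7E)-6-methyl-8-[(1R,5S)-2,6,6-trimethyl-5-(3-methylbut-2-en-1-yl)cyclohex-2-en-1-yl]octa-3,5,7-trien-1-yn-1-yl}silane | CC(C)=CC[C@H]1CC=C(C)[C@@H](/C=C/C(C)=C/C=C/C#C[Si](C)(C)C)C1(C)C | intermediate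
22 | (4S,6R)-1,5,5-trimethyl-4-(3-methylbut-2-en-1-yl)-6-[(1E,3E,5E)-3-methylocta-1,3,5-trien-7-yn-1-yl]cyclohex-1-ene | CC(C)=CC[C@H]1CC=C(C)[C@@H](/C=C/C(C)=C/C=C/C#C)C1(C)C | intermediate
23 | {(1E,3E,5E,7E)-2,6-dimethyl-8-[(1R,5S)-2,6,6-trimethyl-5-(3-methylbut-2-en-1-yl)cyclohex-2-en-1-yl]octa-1,3,5,7-tetraen-1-yl}dimethylalumane | CC(C)=CC[C@H]1CC=C(C)[C@@H](/C=C/C(C)=C/C=C/C(C)=C/[Al](C)C)C1(C)C | intermediate
24 | (4S,6R)-6-[(1E,3E,5E,7E,9E)-10-bromo-3,7-dimethyldeca-1,3,5,7,9-pentaen-1-yl]-1,5,5-trimethyl-4-(3-methylbut-2-en-1-yl)cyclohex-1-ene | CC(C)=CC[C@H]1CC=C(C)[C@@H](/C=C/C(C)=C/C=C/C(C)=C/C=C/Br)C1(C)C | intermediate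
25 | (2E)-2-methyl-4-[(1S)-2,2,4-trimethyl-5-oxocyclohex-3-en-1-yl]but-2-enal | O=C/C(C)=C/C[C@H]1CC(=O)C(C)=CC1(C)C | intermediate
26 | (1S,5S)-5-[(2E)-4-hydroxy-3-methylbut-2-en-1-yl]-2,4,4-trimethylcyclohex-2-en-1-ol | OC/C(C)=C/C[C@H]1C[C@H](O)C(C)=CC1(C)C | intermediate
27 | (1S,5S)-5-[(2E)-4-{[tert-butyl(dimethyl)silyl]oxy}-3-methylbut-2-en-1-yl]-2,4,4-trimethylcyclohex-2-en-1-ol | CC(C)(C)[Si](C)(C)OC/C(C)=C/C[C@H]1C[C@H](O)C(C)=CC1(C)C | intermediate
28 | tributyl({[(1S,5S)-5-[(2E)-4-{[tert-butyl(dimethyl)silyl]oxy}-3-methylbut-2-en-1-yl]-2,4,4-trimethylcyclohex-2-en-1-yl]oxy}methyl)stannane | CC(C)(C)[Si](C)(C)OC/C(C)=C/C[C@H]1C[C@H](OC[Sn](CCCC)(CCCC)CCCC)C(C)=CC1(C)C | intermediate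
29 | ({[(1S,5S)-5-[(2E)-4-{[tert-butyl(dimethyl)silyl]oxy}-3-methylbut-2-en-1-yl]-2,4,4-trimethylcyclohex-2-en-1-yl]oxy}methyl)lithium | CC(C)(C)[Si](C)(C)OC/C(C)=C/C[C@H]1C[C@H](OC[Li])C(C)=CC1(C)C | intermediate
30 | [(1S,5R)-5-[(2E)-4-{[tert-butyl(dimethyl)silyl]oxy}-3-methylbut-2-en-1-yl]-2,6,6-trimethylcyclohex-2-en-1-yl]methanol | CC(C)(C)[Si](C)(C)OC/C(C)=C/C[C@H]1CC=C(C)[C@H](CO)C1(C)C | intermediate
31 | (1S,5R)-5-[(2E)-4-{[tert-butyl(dimethyl)silyl]oxy}-3-methylbut-2-en-1-yl]-2,6,6-trimethylcyclohex-2-ene-1-carbaldehyde | CC(C)(C)[Si](C)(C)OC/C(C)=C/C[C@H]1CC=C(C)[C@H](C=O)C1(C)C | intermediate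
32 | tert-butyl(dimethyl)({(2E)-2-methyl-4-[(1R,5S)-4,6,6-trimethyl-5-[(1E,3E,5E)-3-methyl-8-(trimethylsilyl)octa-1,3,5-trien-7-yn-1-yl]cyclohex-3-en-1-yl]but-2-en-1-yl}oxy)silane | CC(C)(C)[Si](C)(C)OC/C(C)=C/C[C@H]1CC=C(C)[C@H](/C=C/C(C)=C/C=C/C#C[Si](C)(C)C)C1(C)C | intermediate
33 | (2E)-2-methyl-4-[(1R,5S)-4,6,6-trimethyl-5-[(1E,3E,5E)-3-methylocta-1,3,5-trien-7-yn-1-yl]cyclohex-3-en-1-yl]but-2-en-1-ol | OC/C(C)=C/C[C@H]1CC=C(C)[C@H](/C=C/C(C)=C/C=C/C#C)C1(C)C | intermediate
34 | {(1E,3E,5E,7E)-8-[(1S,5R)-5-{(2E)-4-[(dimethylalumanyl)oxy]-3-methylbut-2-en-1-yl}-2,6,6-trimethylcyclohex-2-en-1-yl]-2,6-dimethylocta-1,3,5,7-tetraen-1-yl}dimethylalumane | C[Al](C)OC/C(C)=C/C[C@H]1CC=C(C)[C@H](/C=C/C(C)=C/C=C/C(C)=C/[Al](C)C)C1(C)C | intermediate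
35 | (all-E,2S,6R,2'R,6'S)-2-(3-methylbut-2-enyl)-2'-[(2E)-4-hydroxy-3-methylbut-2-enyl]-ε,ε-carotene | CC(C)=CC[C@H]1CC=C(C)[C@@H](/C=C/C(C)=C/C=C/C(C)=C/C=C/C=C(C)/C=C/C=C(C)/C=C/[C@H]2C(C)=CC[C@H](C/C=C(\C)CO)C2(C)C)C1(C)C | target

**Count**

Total step count: 25. Longest linear sequence: 12 steps (6, 7, 8, 17, 18, 19, 20, 21, 22, 23, 24, 25).

**Steps most likely to fail, with fallbacks**

Step 25. The polyenylalane may not survive the coupling stage. It could lose its metal by protonation, or the E geometry of the alane or of bromide 24 could erode in the Lewis-acidic medium before the C14'–C15' bond is formed. The fallback closes the same bond by a Stille coupling with reversed polarity and isolated partners; it sets out from 33 and 22 and returns at 35. Methylalumination of 33 as in step 25, followed by iodinolysis (I2, THF, −30 °C), would give (2E)-4-[(1R,5S)-5-[(1E,3E,5E,7E)-8-iodo-3,7-dimethylocta-1,3,5,7-tetraen-1-yl]-4,6,6-trimethylcyclohex-3-en-1-yl]-2-methylbut-2-en-1-ol F1. Alane 23, made from 22 as in step 16, would be coupled with (E)-tributyl(2-iodoethenyl)stannane (Pd(PPh3)4, ZnCl2, THF) at its C–I bond to give tributyl{(1E,3E,5E,7E,9E)-4,8-dimethyl-10-[(1R,5S)-2,6,6-trimethyl-5-(3-methylbut-2-en-1-yl)cyclohex-2-en-1-yl]deca-1,3,5,7,9-pentaen-1-yl}stannane F2. F1 and F2 would then be joined under neutral conditions (Pd2(dba)3, AsPh3, NMP, 23 °C) to give 35.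

Step 21 (the same concern holds for step 12). The lithiomethyl ether may undergo a [1,2]-shift or be protonated before it reaches C6', which is flanked by the quaternary C1' and the methyl-bearing C5'. The fallback replaces the intramolecular shift by an intermolecular, picolinate-directed anti-SN2' substitution with a copper reagent; it sets out from 25 and returns at 32.
- Reduction of 25 with (S)-Me-CBS and catecholborane would give the cis-diol (1R,5S)-5-[(2E)-4-hydroxy-3-methylbut-2-en-1-yl]-2,4,4-trimethylcyclohex-2-en-1-ol F3.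
- Selective silylation (TBSCl, imidazole) would give (1R,5S)-5-[(2E)-4-{[tert-butyl(dimethyl)silyl]oxy}-3-methylbut-2-en-1-yl]-2,4,4-trimethylcyclohex-2-en-1-ol F4.
- Acylation (picolinic acid, DCC, DMAP) would give (1R,5S)-5-[(2E)-4-{[tert-butyl(dimethyl)silyl]oxy}-3-methylbut-2-en-1-yl]-2,4,4-trimethylcyclohex-2-en-1-yl pyridine-2-carboxylate F5.
- Bromine–lithium exchange on 5 (t-BuLi, Et2O, −78 °C) would give [(1E)-4-(trimethylsilyl)but-1-en-3-yn-1-yl]lithium F6. After transmetalation (MgBr2, then CuBr·SMe2) this attacks C6' of F5 anti to the leaving group, giving tert-butyl(dimethyl)({(2E)-2-methyl-4-[(1R,5S)-4,6,6-trimethyl-5-[(1E)-4-(trimethylsilyl)but-1-en-3-yn-1-yl]cyclohex-3-en-1-yl]but-2-en-1-yl}oxy)silane F7, with the chain trans to the side chain.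
- K2CO3 in MeOH would give tert-butyl({(2E)-4-[(1R,5S)-5-[(1E)-but-1-en-3-yn-1-yl]-4,6,6-trimethylcyclohex-3-en-1-yl]-2-methylbut-2-en-1-yl}oxy)dimethylsilane F8.
- Methylalumination of F8 and palladium/zinc coupling with 5, as in step 3, would install the C9' methyl and C11'–C14' and give 32.

Step 7. Insertion at the β-carbon next to the quaternary centre may be slow, so that protodeboronation of the vinylboron reagent outruns addition, or the facial selectivity may be insufficient. The fallback gives up the catalytic asymmetric addition for a racemic addition followed by a reagent-controlled reduction that turns the enantiomers into separable diastereomers; it sets out from 12 and returns at 13. Copper-mediated conjugate vinylation (CH2=CHMgBr, CuBr·SMe2, Me3SiCl, THF, −78 °C, then aqueous acid) would give racemic 2,4,4-trimethyl-5-vinylcyclohex-2-en-1-one F9. Reduction with (S)-Me-CBS and catecholborane would give the two (1R)-carbinols, cis (1R,5R)-2,4,4-trimethyl-5-vinylcyclohex-2-en-1-ol F10 and trans (1R,5S)-2,4,4-trimethyl-5-vinylcyclohex-2-en-1-ol F11, which are separated by chromatography. Oxidation of F10 with MnO2 would return 13; at most half of the material can be used.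

Further compounds
F1 | step 25 | (2E)-4-[(1R,5S)-5-[(1E,3E,5E,7E)-8-iodo-3,7-dimethylocta-1,3,5,7-tetraen-1-yl]-4,6,6-trimethylcyclohex-3-en-1-yl]-2-methylbut-2-en-1-ol | OC/C(C)=C/C[C@H]1CC=C(C)[C@H](/C=C/C(C)=C/C=C/C(C)=C/I)C1(C)C
F2 | step 25 | tributyl{(1E,3E,5E,7E,9E)-4,8-dimethyl-10-[(1R,5S)-2,6,6-trimethyl-5-(3-methylbut-2-en-1-yl)cyclohex-2-en-1-yl]deca-1,3,5,7,9-pentaen-1-yl}stannane | CC(C)=CC[C@H]1CC=C(C)[C@@H](/C=C/C(C)=C/C=C/C(C)=C/C=C/[Sn](CCCC)(CCCC)CCCC)C1(C)C
F3 | step 21 | (1R,5S)-5-[(2E)-4-hydroxy-3-methylbut-2-en-1-yl]-2,4,4-trimethylcyclohex-2-en-1-ol | OC/C(C)=C/C[C@H]1C[C@@H](O)C(C)=CC1(C)C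
F4 | step 21 | (1R,5S)-5-[(2E)-4-{[tert-butyl(dimethyl)silyl]oxy}-3-methylbut-2-en-1-yl]-2,4,4-trimethylcyclohex-2-en-1-ol | CC(C)(C)[Si](C)(C)OC/C(C)=C/C[C@H]1C[C@@H](O)C(C)=CC1(C)C
F5 | step 21 | (1R,5S)-5-[(2E)-4-{[tert-butyl(dimethyl)silyl]oxy}-3-methylbut-2-en-1-yl]-2,4,4-trimethylcyclohex-2-en-1-yl pyridine-2-carboxylate | CC(C)(C)[Si](C)(C)OC/C(C)=C/C[C@H]1C[C@@H](OC(=O)c2ccccn2)C(C)=CC1(C)C
F6 | step 21 | [(1E)-4-(trimethylsilyl)but-1-en-3-yn-1-yl]lithium | [Li]/C=C/C#C[Si](C)(C)C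
F7 | step 21 | tert-butyl(dimethyl)({(2E)-2-methyl-4-[(1R,5S)-4,6,6-trimethyl-5-[(1E)-4-(trimethylsilyl)but-1-en-3-yn-1-yl]cyclohex-3-en-1-yl]but-2-en-1-yl}oxy)silane | CC(C)(C)[Si](C)(C)OC/C(C)=C/C[C@H]1CC=C(C)[C@H](/C=C/C#C[Si](C)(C)C)C1(C)C
F8 | step 21 | tert-butyl({(2E)-4-[(1R,5S)-5-[(1E)-but-1-en-3-yn-1-yl]-4,6,6-trimethylcyclohex-3-en-1-yl]-2-methylbut-2-en-1-yl}oxy)dimethylsilane | CC(C)(C)[Si](C)(C)OC/C(C)=C/C[C@H]1CC=C(C)[C@H](/C=C/C#C)C1(C)C
F9 | step 7 | racemic 2,4,4-trimethyl-5-vinylcyclohex-2-en-1-one | C=CC1CC(=O)C(C)=CC1(C)C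
F10 | step 7 | (1R,5R)-2,4,4-trimethyl-5-vinylcyclohex-2-en-1-ol | C=C[C@H]1C[C@@H](O)C(C)=CC1(C)C
F11 | step 7 | (1R,5S)-2,4,4-trimethyl-5-vinylcyclohex-2-en-1-ol | C=C[C@@H]1C[C@@H](O)C(C)=CC1(C)C
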